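A small charge of starting material, 0.10 M fed over 3.0 h in blue, stands against a large one, 0.40 M put in at the start in green. The next run goes to the flask that ends higher in percent of its own charge.

common to all: free catalyst 0.20 mM

| run | starting material | gas | temperature | remark | time |
|---|---|---|---|---|---|
| Thursday's | 0.18 M (fed, over 3.0 h) | 5.2 mM (held) | −10 °C | run made earlier |  |
| Wednesday's | 0.43 M (fed, over 3.0 h) | 5.2 mM (held) | 5 °C | run made earlier |  |
| green | 0.40 M | 5.2 mM | 5 °C | everything together at the start | 12 h |
| blue | 0.10 M (fed, over 3.0 h) | 5.2 mM (held) | 5 °C |  | 12 h |

- Thursday's (time / h: target / %): 5.00: 3; 10.0: 8; 15.0: 12; 20.0: 21; 25.0: 20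
- Wednesday's (time / h: target / %): 1.00: 0; 3.00: 0; 6.00: 4; 8.00: 7; 12.0: 11

(scatter of a reading: 2 percentage points)

- the flask that ends with the higher amount of target, in percent of the starting material charged, or "neither" when 2 percentage points or less lies between them (green / blue / neither)
- final target, as a percentage of the starting material charged, in green
- final target, as a percentage of the starting material charged, in blue

Wednesday's run has the same temperature and gas as both flasks, so it sets the measure. Its last reading, 11% of 0.43 M, with a scatter of 2 percentage points, is 47.3 mM of target. Call this the batch output, the target concentration made at 5 °C by 12.0 h. That output is about ten times the 5.2 mM of gas held in Wednesday's flask, and it amounts to about 236 turnovers of the 0.20 mM of free catalyst charged. This reckoning assumes that the batch output depends neither on the charge nor on how it goes in.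

Dividing the batch output by each charge gives 11.8% in green and 47.3% in blue, so blue ends higher. Blue's charge is about a quarter of Wednesday's, a range Wednesday's run does not test, so blue's figure is the weaker one. The decision still falls on blue.

The forecast also says blue, with 11.5% in green and a lower figure than this reckoning for blue, 38%, trimmed for “partial desaturation as starting material falls”.

The flask gives blue, with 12.9% in green and 32.1% in blue.

    catalyst intermediate B → catalyst intermediate C (k = 0.210 s⁻¹, Ea = 77.0 kJ mol⁻¹)
    starting material + free catalyst ⇌ catalyst intermediate A (K = 5.70 L mol⁻¹, k = 0.130 L mol⁻¹ s⁻¹, Ea = 49.0 kJ mol⁻¹, ΔH = 13.0 kJ mol⁻¹)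
    gas ⇌ reagent, rate k3*(csat - [reagent]) (kL = 3.10 × 10⁻⁴ s⁻¹)
    reagent + catalyst intermediate A → catalyst intermediate B (k = 9.40 L mol⁻¹ s⁻¹, Ea = 43.0 kJ mol⁻¹)
    catalyst intermediate C → free catalyst + target (k = 0.0670 s⁻¹, Ea = 64.0 kJ mol⁻¹)
    (constants at 5 °C)

As concentrations, green holds 51.6 mM of target, close to the batch output of 47.3 mM, while blue holds 32.1 mM, less than that output. In green at 12.0 h, reagent has a half-life of 0.21 h by its step onto catalyst intermediate A, far shorter than the run, and catalyst intermediate A, the resting state there, carries 49.7% of the catalyst against 14.2% in blue. For the neighbour of green with 1.0 M of starting material, the batch output gives 4.73%, and the computed flask gives 5.55%.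

(The data were computed from invented constants; scatter was added.)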